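## Retrosynthetic overview

- The chalcone is unmasked last: hydroxide opens a 5‑methoxyflavanone (retro‑oxa‑Michael) in the same operation that removes two aryl acetates and one aryl tosylate.
- Key step: one flask, one acid, four components (an (S)‑homoallylic alcohol, two equivalents of 4‑acetoxybenzaldehyde, 2',4'‑dihydroxy‑6'‑methoxyacetophenone). Prins cyclization/Friedel–Crafts arylation closes the all‑cis 2,4,6‑trisubstituted tetrahydropyran; Claisen–Schmidt condensation/oxa‑Michael addition closes the chromanone.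
- The only pre‑set stereocentre (pyran C6) comes from an Ir‑catalysed enantioselective C‑allylation of a primary alcohol; C2 and C4 follow from the chair Prins transition state and equatorial arene capture.
- Ring order: tetrahydropyran first, chromanone second (same flask); the chromanone is reopened in the final step.

Assumption: the (R)‑bisphosphine in step 2 is the antipode that gives the 3S alcohol (otherwise the S ligand is used); C‑2 of the chromanone ring in 10 forms as an epimer mixture, which does not matter because step 4 destroys that centre.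

## Route

**Step 1**
Reactants: 1 4‑(3‑hydroxypropyl)phenol
Product: 2 4‑(3‑hydroxypropyl)phenyl 4‑methylbenzenesulfonate
Conditions: TsCl (1.05 equiv), K2CO3 (1.5 equiv), acetone, 0 °C → rt
Reagents that add atoms: p‑toluenesulfonyl chloride, Cc1ccc(cc1)S(=O)(=O)Cl
Why: Chemoselective O‑sulfonylation: carbonate deprotonates only the phenol, so the phenoxide is tosylated while the primary alcohol stays free for step 2, and the electron‑poor aryl sulfonate survives the Ir catalysis and the acid of step 3; no stereocentre is involved.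

**Step 2**
Reactants: 2 4‑(3‑hydroxypropyl)phenyl 4‑methylbenzenesulfonate; 3 allyl acetate (10 equiv)
Product: 5 4‑[(3S)‑3‑hydroxyhex‑5‑en‑1‑yl]phenyl 4‑methylbenzenesulfonate, via 4‑(3‑oxopropyl)phenyl 4‑methylbenzenesulfonate 4 (not isolated)
Conditions: [Ir(cod)Cl]2 (2.5 mol %), (R)‑Cl,MeO‑BIPHEP (5 mol %), 4‑Cl‑3‑NO2‑C6H3CO2H (10 mol %), Cs2CO3 (20 mol %), THF, 100 °C
Reagents that add atoms: none
Why: Krische iridium‑catalysed transfer‑hydrogenative carbonyl allylation: the cyclometallated Ir C,O‑benzoate dehydrogenates 2 to aldehyde 4 and, as its π‑allyl complex formed from 3, adds the allyl group through a closed chair‑like transition state in which the chiral bisphosphine selects the aldehyde face, setting the carbinol centre (future pyran C6) as S.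

**Step 3 (key step)**
Reactants: 5 4‑[(3S)‑3‑hydroxyhex‑5‑en‑1‑yl]phenyl 4‑methylbenzenesulfonate; 6 4‑formylphenyl acetate (2.6 equiv in two portions); 7 1‑(2,4‑dihydroxy‑6‑methoxyphenyl)ethan‑1‑one
Product: 10 (2RS)‑2‑(4‑acetoxyphenyl)‑8‑[(2S,4R,6S)‑2‑(4‑acetoxyphenyl)‑6‑{2‑[4‑(tosyloxy)phenyl]ethyl}oxan‑4‑yl]‑7‑hydroxy‑5‑methoxy‑2,3‑dihydro‑4H‑chromen‑4‑one, via Prins/Friedel–Crafts ketone 8 (not isolated), via chalcone 9 (not isolated)
Conditions: TfOH (20 mol %), 4 Å MS, CH2Cl2, −40 → 0 °C (5 1.0 equiv, 7 1.1 equiv, 6 1.1 equiv); then 6 (1.5 equiv), TfOH (30 mol %), 40 °C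
Reagents that add atoms: none
Why: Proposed new method: a one‑flask merger of two acid‑promoted processes that are each known separately — (i) tandem Prins cyclization/Friedel–Crafts arylation, in which the (E)‑oxocarbenium ion from 5 and 6 closes through a chair with both substituents equatorial (2,6‑cis) and the secondary oxan‑4‑yl cation is captured equatorially by C‑3 of 7 (between the two hydroxyls, para to OMe), so C2 and C4 are set cis to the existing C6 centre, and (ii) acid‑catalysed Claisen–Schmidt condensation of the acetyl group with the second portion of 6 followed by 6‑endo oxa‑Michael closure of the 2'‑OH (the xanthohumol → isoxanthohumol type isomerisation); the acetoxy group on 6 suppresses 2‑oxonia‑Cope racemisation and benzylic ionisation, and the closest known reactions are the three‑component Prins/Friedel–Crafts synthesis of 4‑aryl‑tetrahydropyrans and the acid‑mediated flavanone synthesis from 2'‑hydroxyacetophenones and benzaldehydes.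

**Step 4**
Reactants: 10 (2RS)‑2‑(4‑acetoxyphenyl)‑8‑[(2S,4R,6S)‑2‑(4‑acetoxyphenyl)‑6‑{2‑[4‑(tosyloxy)phenyl]ethyl}oxan‑4‑yl]‑7‑hydroxy‑5‑methoxy‑2,3‑dihydro‑4H‑chromen‑4‑one
Product: 12 (E)‑1‑{2,4‑dihydroxy‑3‑[(2S,4R,6S)‑2‑(4‑hydroxyphenyl)‑6‑[2‑(4‑hydroxyphenyl)ethyl]oxan‑4‑yl]‑6‑methoxyphenyl}‑3‑(4‑hydroxyphenyl)prop‑2‑en‑1‑one, via chalcone monotosylate 11 (not isolated)
Conditions: 50% aq KOH–EtOH (1:1), Ar, 50 °C; then poured into ice‑cold 2 M HCl (pH 3)
Reagents that add atoms: none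
Why: Hydroxide cleaves the two aryl acetates (acyl–O) and the aryl tosylate (S–O) and opens the chromanone by E1cB retro‑oxa‑Michael elimination to the (E)‑chalcone, which is the resting state as its polyphenolate in concentrated alkali (the medium in which 2'‑hydroxy‑6'‑methoxychalcones are made by Claisen–Schmidt condensation); the chromanone C‑2 centre is destroyed, the three pyran centres are untouched, and fast cold acidification prevents re‑closure.

## Compound list

1 | 4‑(3‑hydroxypropyl)phenol | OCCCc1ccc(O)cc1 | starting material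
2 | 4‑(3‑hydroxypropyl)phenyl 4‑methylbenzenesulfonate | Cc1ccc(cc1)S(=O)(=O)Oc1ccc(CCCO)cc1 | intermediate
3 | allyl acetate (prop‑2‑en‑1‑yl acetate) | CC(=O)OCC=C | starting material
4 | 4‑(3‑oxopropyl)phenyl 4‑methylbenzenesulfonate | Cc1ccc(cc1)S(=O)(=O)Oc1ccc(CCC=O)cc1 | intermediate
5 | 4‑[(3S)‑3‑hydroxyhex‑5‑en‑1‑yl]phenyl 4‑methylbenzenesulfonate | C=CC[C@@H](O)CCc1ccc(OS(=O)(=O)c2ccc(C)cc2)cc1 | intermediate
6 | 4‑formylphenyl acetate (4‑acetoxybenzaldehyde) | CC(=O)Oc1ccc(C=O)cc1 | starting material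
7 | 1‑(2,4‑dihydroxy‑6‑methoxyphenyl)ethan‑1‑one | COc1cc(O)cc(O)c1C(C)=O | starting material
8 | 1‑{3‑[(2S,4R,6S)‑2‑(4‑acetoxyphenyl)‑6‑{2‑[4‑(tosyloxy)phenyl]ethyl}oxan‑4‑yl]‑2,4‑dihydroxy‑6‑methoxyphenyl}ethan‑1‑one | COc1cc(O)c([C@@H]2C[C@H](CCc3ccc(OS(=O)(=O)c4ccc(C)cc4)cc3)O[C@H](c3ccc(OC(C)=O)cc3)C2)c(O)c1C(C)=O | intermediate
9 | (E)‑1‑{3‑[(2S,4R,6S)‑2‑(4‑acetoxyphenyl)‑6‑{2‑[4‑(tosyloxy)phenyl]ethyl}oxan‑4‑yl]‑2,4‑dihydroxy‑6‑methoxyphenyl}‑3‑(4‑acetoxyphenyl)prop‑2‑en‑1‑one | COc1cc(O)c([C@@H]2C[C@H](CCc3ccc(OS(=O)(=O)c4ccc(C)cc4)cc3)O[C@H](c3ccc(OC(C)=O)cc3)C2)c(O)c1C(=O)/C=C/c1ccc(OC(C)=O)cc1 | intermediate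
10 | (2RS)‑2‑(4‑acetoxyphenyl)‑8‑[(2S,4R,6S)‑2‑(4‑acetoxyphenyl)‑6‑{2‑[4‑(tosyloxy)phenyl]ethyl}oxan‑4‑yl]‑7‑hydroxy‑5‑methoxy‑2,3‑dihydro‑4H‑chromen‑4‑one (chromanone C‑2 undefined, epimer mixture) | COc1cc(O)c([C@@H]2C[C@H](CCc3ccc(OS(=O)(=O)c4ccc(C)cc4)cc3)O[C@H](c3ccc(OC(C)=O)cc3)C2)c2OC(c3ccc(OC(C)=O)cc3)CC(=O)c12 | intermediate
11 | (E)‑1‑{2,4‑dihydroxy‑3‑[(2S,4R,6S)‑2‑(4‑hydroxyphenyl)‑6‑{2‑[4‑(tosyloxy)phenyl]ethyl}oxan‑4‑yl]‑6‑methoxyphenyl}‑3‑(4‑hydroxyphenyl)prop‑2‑en‑1‑one | COc1cc(O)c([C@@H]2C[C@H](CCc3ccc(OS(=O)(=O)c4ccc(C)cc4)cc3)O[C@H](c3ccc(O)cc3)C2)c(O)c1C(=O)/C=C/c1ccc(O)cc1 | intermediate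
12 | (E)‑1‑{2,4‑dihydroxy‑3‑[(2S,4R,6S)‑2‑(4‑hydroxyphenyl)‑6‑[2‑(4‑hydroxyphenyl)ethyl]oxan‑4‑yl]‑6‑methoxyphenyl}‑3‑(4‑hydroxyphenyl)prop‑2‑en‑1‑one (CNP0215517.1) | COc1cc(O)c([C@@H]2C[C@H](CCc3ccc(O)cc3)O[C@H](c3ccc(O)cc3)C2)c(O)c1C(=O)/C=C/c1ccc(O)cc1 | target

## Step count and risk

Total steps: 4. Longest linear sequence: 4 (1 → 2 → 5 → 10 → 12).

**Most likely to fail, 1: step 3.** The acylphloroglucinol may capture the oxanyl cation slowly or at C‑5 instead of C‑3, and in the second stage the aldehyde may hydroxyalkylate the arene instead of condensing with the acetyl group. The fallback sets out from 7 and closes the chromanone first: 7 and one equivalent of 6 (TfOH cat., ClCH2CH2Cl, 60 °C) give the flavanone 4‑[(2RS)‑7‑hydroxy‑5‑methoxy‑4‑oxo‑3,4‑dihydro‑2H‑chromen‑2‑yl]phenyl acetate F1, in which the acetyl group is already spent. F1 then serves as the Friedel–Crafts partner in a separate, stoichiometric BF3·OEt2‑mediated Prins cyclization of 5 with one equivalent of 6 (CH2Cl2, −20 °C), arene capture now occurring at C‑8 of the chromanone. This comes back to the route at 10.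

**Most likely to fail, 2: step 4.** The chalcone/flavanone equilibrium can fall back to the flavanone in dilute base or on slow neutralisation, and hot alkali can cause retro‑aldol cleavage. The fallback sets out from 8, isolated by quenching step 3 after its first stage. Saponification (KOH, MeOH–H2O, 65 °C) gives the tetraphenol ketone 1‑{2,4‑dihydroxy‑3‑[(2S,4R,6S)‑2‑(4‑hydroxyphenyl)‑6‑[2‑(4‑hydroxyphenyl)ethyl]oxan‑4‑yl]‑6‑methoxyphenyl}ethan‑1‑one F2. The enone is then built last by Claisen–Schmidt condensation of F2 with 4‑hydroxybenzaldehyde (60% aq KOH, EtOH, rt), so no ring opening is needed and the chalcone never sees hot base. This arrives directly at 12.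

**Most likely to fail, 3: step 2.** The ee may be insufficient for an unbranched aliphatic alcohol, or the conversion slow. The fallback sets out from 2: oxidise it to 4 and isolate the aldehyde (TEMPO cat., PhI(OAc)2, CH2Cl2), then allylate with stoichiometric (+)‑B‑allyldiisopinocampheylborane [from (−)‑α‑pinene] (Et2O, −78 °C; NaBO3 work‑up). This is reagent‑controlled allylboration through a Zimmerman–Traxler chair and returns to 5; no new compound is involved.

## Further compounds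

F1 | step 3 | 4‑[(2RS)‑7‑hydroxy‑5‑methoxy‑4‑oxo‑3,4‑dihydro‑2H‑chromen‑2‑yl]phenyl acetate | COc1cc(O)cc2OC(c3ccc(OC(C)=O)cc3)CC(=O)c12
F2 | step 4 | 1‑{2,4‑dihydroxy‑3‑[(2S,4R,6S)‑2‑(4‑hydroxyphenyl)‑6‑[2‑(4‑hydroxyphenyl)ethyl]oxan‑4‑yl]‑6‑methoxyphenyl}ethan‑1‑one | COc1cc(O)c([C@@H]2C[C@H](CCc3ccc(O)cc3)O[C@H](c3ccc(O)cc3)C2)c(O)c1C(C)=O
F0 | step 2 | none | none
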